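Retrosynthesis: the two benzyl ethers on flavone 1 come off last and ring C of flavone 2 is taken back to the flavanone. Ring A of flavone 2 is then cut at C8–C8a and C4a–C5 (Diels–Alder) into the Brassard diene and a 2-aryl-5-(phenylsulfinyl)-2,3-dihydro-4-pyranone.
That dihydropyranone is cut at O1–C6 and C2–C3 (hetero-Diels–Alder) to a 4-formylphenyl ether; the diaryl ether C–O bond (SNAr) and the C8–O bond of flavone 1 (Elbs) lead back to acacetin.
Forward: flavone 1 is bought as acacetin, the ether bridge is joined, the pyranone ring (future ring C of flavone 2) is built, ring A of flavone 2 is closed, then ring C is dehydrogenated and the benzyl groups are removed.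
Enabling feature: ring A of flavone 2 has OH at C5 (hydrogen-bonded to C4=O) and OMe at C7. This is the pattern the diene delivers from its ketene acetal carbon and its 3-methoxy carbon, so no phenol of the dimer needs selective methylation.
A sulfoxide sits on the dienophile carbon that becomes C4a: it activates C5=C6 and leaves by thermal syn-elimination with the cis hydrogen on C8a. The ring is kept at the 2,3-dihydro level so that the dehydrogenation falls on a flavanone.
Stereochemistry: the target has no stereocentre; C2 of the dihydropyranone/flavanone and the sulfoxide sulfur are formed racemic and are erased in steps 8 and 9.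

Key step: step 8

Remark: compounds 9–12 and 16–18 are racemates or diastereomer mixtures whose stereocentres do not survive, so their SMILES carry no configuration. "Ar" denotes 4-{[5,7-bis(benzyloxy)-4'-methoxyflavon-8-yl]oxy}phenyl.

Step 1
Reactants: 1 acacetin (5,7-dihydroxy-4'-methoxyflavone)
Product: 2 7-O-benzylacacetin (7-benzyloxy-5-hydroxy-4'-methoxyflavone)
Conditions: BnBr, K2CO3, acetone, reflux
Reagents that add atoms: benzyl bromide, BrCc1ccccc1
Why: Williamson ether synthesis; the unchelated, more acidic 7-OH is alkylated, while the 5-OH is held in a hydrogen bond to the C4 carbonyl and stays free under mild carbonate conditions.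

Step 2
Reactants: 2 7-O-benzylacacetin
Product: 4 7-benzyloxy-5,8-dihydroxy-4'-methoxyflavone, via aryl sulfate potassium salt 3 (not isolated)
Conditions: K2S2O8, aq. KOH, pyridine, 15–20 °C; then 2 M HCl, 80 °C
Reagents that add atoms: potassium peroxodisulfate, [K+].[K+].[O-]S(=O)(=O)OOS(=O)(=O)[O-]
Why: Elbs persulfate oxidation; the 5-phenolate attacks the peroxide oxygen through its para carbon C8 to give aryl sulfate 3, and acid hydrolysis frees the 8-OH, as is standard for 5-hydroxy-7-alkoxyflavones.

Step 3
Reactants: 4 7-benzyloxy-5,8-dihydroxy-4'-methoxyflavone; 5 4-fluorobenzaldehyde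
Product: 6 7-benzyloxy-8-(4-formylphenoxy)-5-hydroxy-4'-methoxyflavone
Conditions: K2CO3, DMF, 90 °C, argon
Reagents that add atoms: none
Why: Nucleophilic aromatic substitution (SNAr); the unchelated 8-phenoxide displaces fluoride para to the formyl group, the chelated 5-OH being far less nucleophilic, and exclusion of air protects the hydroquinone.

Step 4
Reactants: 6 7-benzyloxy-8-(4-formylphenoxy)-5-hydroxy-4'-methoxyflavone
Product: 7 5,7-bis(benzyloxy)-8-(4-formylphenoxy)-4'-methoxyflavone
Conditions: BnBr, K2CO3, DMF, 70 °C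
Reagents that add atoms: benzyl bromide, BrCc1ccccc1
Why: Williamson ether synthesis under forcing conditions alkylates the chelated 5-OH; the aldehyde is inert to carbonate and benzyl bromide, and capping this phenol keeps it away from the Lewis acid and the sulfenyl chloride of step 5.

Step 5
Reactants: 7 5,7-bis(benzyloxy)-8-(4-formylphenoxy)-4'-methoxyflavone; 8 Danishefsky diene, (E)-1-methoxy-3-(trimethylsilyloxy)buta-1,3-diene
Product: 11 2-Ar-5-(phenylthio)-2,3-dihydro-4H-pyran-4-one (racemic), via silyl enol ether cycloadduct 9 (not isolated), via methoxy phenylthio ketone 10 (not isolated)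
Conditions: Eu(fod)3 (10 mol%; fod = 6,6,7,7,8,8,8-heptafluoro-2,2-dimethyloctane-3,5-dionate), CH2Cl2, rt; PhSCl, −78 °C; TFA, 0 °C to rt
Reagents that add atoms: benzenesulfenyl chloride, ClSc1ccccc1
Why: Lanthanide-catalysed hetero-Diels–Alder reaction of the aldehyde with the Danishefsky diene gives silyl enol ether 9, which is far more nucleophilic than any arene present and is sulfenylated next to the acetal carbon (10); TFA-induced β-elimination of methanol then gives the α-phenylthio enone as a racemate.

Step 6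
Reactants: 11 2-Ar-5-(phenylthio)-2,3-dihydro-4H-pyran-4-one
Product: 12 2-Ar-5-(phenylsulfinyl)-2,3-dihydro-4H-pyran-4-one (mixture of diastereomers)
Conditions: mCPBA (1.0 equiv), NaHCO3, CH2Cl2, −40 °C
Reagents that add atoms: mCPBA, OOC(=O)c1cccc(Cl)c1
Why: Sulfide-to-sulfoxide oxidation with one equivalent of peracid at low temperature; sulfur is the most nucleophilic site, the push–pull alkene and the flavone are electron-poor, and the uncontrolled sulfur stereocentre is irrelevant because the group is expelled in step 8.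

Step 7
Reactants: 13 methyl (E)-3-methoxybut-2-enoate
Product: 15 Brassard diene [1,3-dimethoxy-1-(trimethylsilyloxy)buta-1,3-diene], via lithium dienolate 14 (not isolated)
Conditions: LiN(iPr)2, THF, −78 °C; TMSCl, −78 °C to rt
Reagents that add atoms: chlorotrimethylsilane, C[Si](C)(C)Cl
Why: Silyl ketene acetal formation; γ-deprotonation of the β-methoxy enoate gives lithium dienolate 14, which is silylated on oxygen, the standard preparation of this diene (its ketene acetal geometry does not matter in step 8).

Step 8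
Reactants: 12 2-Ar-5-(phenylsulfinyl)-2,3-dihydro-4H-pyran-4-one; 15 Brassard diene
Product: 18 5,7-bis(benzyloxy)-8-[4-(5-hydroxy-7-methoxy-4-oxochroman-2-yl)phenoxy]-4'-methoxyflavone (racemic flavanone), via sulfinyl cycloadduct 16 (not isolated), via silyl ketal 17 (not isolated)
Conditions: 15 (3 equiv), toluene, 80–110 °C; then 1 M HCl, THF, rt
Reagents that add atoms: none
Why: Proposed new method: the electron-rich diene 15 should add across C5=C6 of 12, the only alkene made electron-poor by both the ketone and a geminal sulfinyl group, with its CH2 terminus bonding to the oxygen-bearing β-carbon C6 (future C8a) and its ketene acetal carbon to C5 (future C4a), either as a concerted [4+2] cycloaddition or as a Mukaiyama–Michael addition followed by 6-exo-trig attack of the α-sulfinyl enolate on the silylated ester cation, and in both cases ring A closes as a six-membered carbocycle. In the cis-fused adduct 16 the sulfinyl group on C4a and the hydrogen on C8a are syn, so thermal sulfoxide elimination gives the C4a=C8a bond of 17 directly, something a halide on C4a could not do because H-8a is neither acidic nor anti to it. Dilute acid then removes methanol and the silyl group from the mixed ketal at C5, and ring A becomes aromatic with OH at C5 and OMe at C7. The closest known reaction types are Diels–Alder additions of dienes to 3-sulfinylchromones with loss of sulfenic acid and the benzannulation of haloquinones with this diene; a 5-sulfinyl-2,3-dihydro-4-pyranone as dienophile is untested. No new stereocentre survives: C4a and C8a become sp2, and C2 stays racemic until step 9 removes it. The selectivity needed is the orientation of the diene, secured by the matching polarity of the enone/vinyl sulfoxide (β-carbon electrophilic) and the diene (CH2 nucleophilic), and the choice of alkene, secured because the C2=C3 bond of flavone 1 is aryl-substituted and has no second activating group.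

Step 9
Reactants: 18 racemic flavanone
Product: 19 5,7-bis(benzyloxy)-8-[4-(5-hydroxy-7-methoxy-4-oxo-4H-chromen-2-yl)phenoxy]-4'-methoxyflavone
Conditions: I2 (10 mol%), DMSO, 120 °C
Reagents that add atoms: none
Why: Iodine-catalysed dehydrogenation of a flavanone to a flavone in DMSO (α-iodination at C3, loss of HI, reoxidation of HI by DMSO), a standard transformation that tolerates benzyl ethers and the chelated 5-OH and erases the C2 stereocentre.

Step 10
Reactants: 19 5,7-di-O-benzyl ether of the target
Product: 20 target, 5,7-dihydroxy-8-[4-(5-hydroxy-7-methoxy-4-oxo-4H-chromen-2-yl)phenoxy]-4'-methoxyflavone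
Conditions: H2 (1 atm), Pd/C, THF–MeOH, rt
Reagents that add atoms: none
Why: Catalytic hydrogenolysis of the two aryl benzyl ethers; the methyl ethers, the diaryl ether and both flavone enones should be untouched at balloon pressure and room temperature.

Compound list
1 | acacetin (5,7-dihydroxy-4'-methoxyflavone) | COc1ccc(-c2cc(=O)c3c(O)cc(O)cc3o2)cc1 | starting material
2 | 7-O-benzylacacetin (7-benzyloxy-5-hydroxy-4'-methoxyflavone) | COc1ccc(-c2cc(=O)c3c(O)cc(OCc4ccccc4)cc3o2)cc1 | intermediate
3 | potassium 7-benzyloxy-5-hydroxy-4'-methoxyflavon-8-yl sulfate (not isolated) | COc1ccc(-c2cc(=O)c3c(O)cc(OCc4ccccc4)c(OS(=O)(=O)[O-])c3o2)cc1.[K+] | intermediate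
4 | 7-benzyloxy-5,8-dihydroxy-4'-methoxyflavone | COc1ccc(-c2cc(=O)c3c(O)cc(OCc4ccccc4)c(O)c3o2)cc1 | intermediate
5 | 4-fluorobenzaldehyde | O=Cc1ccc(F)cc1 | starting material
6 | 7-benzyloxy-8-(4-formylphenoxy)-5-hydroxy-4'-methoxyflavone | COc1ccc(-c2cc(=O)c3c(O)cc(OCc4ccccc4)c(Oc4ccc(C=O)cc4)c3o2)cc1 | intermediate
7 | 5,7-bis(benzyloxy)-8-(4-formylphenoxy)-4'-methoxyflavone | COc1ccc(-c2cc(=O)c3c(OCc4ccccc4)cc(OCc4ccccc4)c(Oc4ccc(C=O)cc4)c3o2)cc1 | intermediate
8 | Danishefsky diene, (E)-1-methoxy-3-(trimethylsilyloxy)buta-1,3-diene | CO/C=C/C(=C)O[Si](C)(C)C | starting material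
9 | 2-Ar-6-methoxy-4-(trimethylsilyloxy)-3,6-dihydro-2H-pyran (hetero-Diels–Alder adduct, not isolated) | COc1ccc(-c2cc(=O)c3c(OCc4ccccc4)cc(OCc4ccccc4)c(Oc4ccc(C5CC(O[Si](C)(C)C)=CC(OC)O5)cc4)c3o2)cc1 | intermediate
10 | 2-Ar-6-methoxy-5-(phenylthio)tetrahydro-4H-pyran-4-one (not isolated) | COc1ccc(-c2cc(=O)c3c(OCc4ccccc4)cc(OCc4ccccc4)c(Oc4ccc(C5CC(=O)C(Sc6ccccc6)C(OC)O5)cc4)c3o2)cc1 | intermediate
11 | 2-Ar-5-(phenylthio)-2,3-dihydro-4H-pyran-4-one (racemic) | COc1ccc(-c2cc(=O)c3c(OCc4ccccc4)cc(OCc4ccccc4)c(Oc4ccc(C5CC(=O)C(Sc6ccccc6)=CO5)cc4)c3o2)cc1 | intermediate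
12 | 2-Ar-5-(phenylsulfinyl)-2,3-dihydro-4H-pyran-4-one (diastereomer mixture) | COc1ccc(-c2cc(=O)c3c(OCc4ccccc4)cc(OCc4ccccc4)c(Oc4ccc(C5CC(=O)C(S(=O)c6ccccc6)=CO5)cc4)c3o2)cc1 | intermediate
13 | methyl (E)-3-methoxybut-2-enoate | CO/C(C)=C/C(=O)OC | starting material
14 | lithium 1,3-dimethoxybuta-1,3-dien-1-olate (not isolated) | [Li+].C=C(OC)C=C([O-])OC | intermediate
15 | Brassard diene, 1,3-dimethoxy-1-(trimethylsilyloxy)buta-1,3-diene (drawn as the E ketene acetal) | C=C(OC)/C=C(\OC)O[Si](C)(C)C | intermediate
16 | 2-Ar-5,7-dimethoxy-4a-(phenylsulfinyl)-5-(trimethylsilyloxy)-2,3,4a,5,8,8a-hexahydro-4H-chromen-4-one (cis-fused cycloadduct, not isolated) | COc1ccc(-c2cc(=O)c3c(OCc4ccccc4)cc(OCc4ccccc4)c(Oc4ccc(C5CC(=O)C6(S(=O)c7ccccc7)C(OC)(O[Si](C)(C)C)C=C(OC)CC6O5)cc4)c3o2)cc1 | intermediate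
17 | 2-Ar-5,7-dimethoxy-5-(trimethylsilyloxy)-2,3,5,8-tetrahydro-4H-chromen-4-one (not isolated) | COc1ccc(-c2cc(=O)c3c(OCc4ccccc4)cc(OCc4ccccc4)c(Oc4ccc(C5CC(=O)C6=C(CC(OC)=CC6(OC)O[Si](C)(C)C)O5)cc4)c3o2)cc1 | intermediate
18 | 5,7-bis(benzyloxy)-8-[4-(5-hydroxy-7-methoxy-4-oxochroman-2-yl)phenoxy]-4'-methoxyflavone (racemic) | COc1ccc(-c2cc(=O)c3c(OCc4ccccc4)cc(OCc4ccccc4)c(Oc4ccc(C5CC(=O)c6c(O)cc(OC)cc6O5)cc4)c3o2)cc1 | intermediate
19 | 5,7-bis(benzyloxy)-8-[4-(5-hydroxy-7-methoxy-4-oxo-4H-chromen-2-yl)phenoxy]-4'-methoxyflavone | COc1ccc(-c2cc(=O)c3c(OCc4ccccc4)cc(OCc4ccccc4)c(Oc4ccc(-c5cc(=O)c6c(O)cc(OC)cc6o5)cc4)c3o2)cc1 | intermediate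
20 | 5,7-dihydroxy-8-[4-(5-hydroxy-7-methoxy-4-oxo-4H-chromen-2-yl)phenoxy]-4'-methoxyflavone (CNP0124888.0) | COc1ccc(-c2cc(=O)c3c(O)cc(O)c(Oc4ccc(-c5cc(=O)c6c(O)cc(OC)cc6o5)cc4)c3o2)cc1 | target

Total step count: 10. Longest linear sequence: 9 steps (steps 1–6, 8, 9, 10); step 7 is a one-step side branch.

Steps most likely to fail

Step 8 (proposed new method). The diene may decompose, or be consumed by silyl transfer to the sulfoxide oxygen, before it adds to a push–pull alkene. Michael addition may also be followed by opening of the pyranone ring instead of ring closure, and silanol may be lost from the ketal in place of methanol. The fallback builds flavone 2 by chalcone chemistry, sets out from aldehyde 7 and returns at target 20. Claisen–Schmidt condensation of 7 with commercial 2'-hydroxy-4',6'-dimethoxyacetophenone (KOH, EtOH–THF, rt) should give the (E)-2'-hydroxychalcone F1. Oxidative cyclization (I2 cat., DMSO, 130 °C) should close ring C to the 5,7-dimethoxyflavone F2. BCl3 (excess, CH2Cl2, −78 to 0 °C) should then cleave the chelated 5-methyl ether of flavone 2 and both benzyl ethers of flavone 1 in one operation, leaving the 7- and 4'-methyl ethers, to give 20.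

Step 2. The persulfate attack may stall at low conversion, the hydroquinone may be over-oxidized in aerated alkali, and the benzyl ether may be partly lost in the hot acid hydrolysis. The fallback installs the ether oxygen by copper catalysis, sets out from 2 and returns at 7, so it also by-passes step 3. Benzylation of the 5-OH (BnBr, K2CO3, DMF, 70 °C) should give 5,7-di-O-benzylacacetin F3. Iodination (NIS, TFA cat., MeCN, rt) should take place at C8, the usual site for 5,7-dialkoxyflavones, to give the 8-iodoflavone F4. Ullmann ether coupling of F4 with 4-hydroxybenzaldehyde (CuI, picolinic acid, K3PO4, DMSO, 90 °C) should give 7.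

Step 5. Cycloaddition to the electron-rich aldehyde may be incomplete, the silyl enol ether may hydrolyse before it is sulfenylated, and excess diene competes for the sulfenyl chloride. The fallback separates ring formation from sulfur introduction, sets out from 7 and returns at 11. BF3·OEt2-promoted cyclocondensation of 7 with 8 (CH2Cl2, −78 °C; then TFA) should give the 2-Ar-2,3-dihydro-4H-pyran-4-one F5. α-Iodination of the enone with I2/pyridine (CH2Cl2, rt), which does not touch the arenes, should give the 5-iodo enone F6. Copper-catalysed C–S coupling with thiophenol (CuI, neocuproine, K3PO4, toluene, 100 °C) should give vinyl sulfide 11.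

Further compounds
F1 | step 8 | (E)-1-(2-hydroxy-4,6-dimethoxyphenyl)-3-Ar-prop-2-en-1-one (2'-hydroxychalcone) | COc1ccc(-c2cc(=O)c3c(OCc4ccccc4)cc(OCc4ccccc4)c(Oc4ccc(/C=C/C(=O)c5c(O)cc(OC)cc5OC)cc4)c3o2)cc1
F2 | step 8 | 5,7-bis(benzyloxy)-8-[4-(5,7-dimethoxy-4-oxo-4H-chromen-2-yl)phenoxy]-4'-methoxyflavone | COc1ccc(-c2cc(=O)c3c(OCc4ccccc4)cc(OCc4ccccc4)c(Oc4ccc(-c5cc(=O)c6c(OC)cc(OC)cc6o5)cc4)c3o2)cc1
F3 | step 2 | 5,7-di-O-benzylacacetin [5,7-bis(benzyloxy)-4'-methoxyflavone] | COc1ccc(-c2cc(=O)c3c(OCc4ccccc4)cc(OCc4ccccc4)cc3o2)cc1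
F4 | step 2 | 5,7-bis(benzyloxy)-8-iodo-4'-methoxyflavone | COc1ccc(-c2cc(=O)c3c(OCc4ccccc4)cc(OCc4ccccc4)c(I)c3o2)cc1
F5 | step 5 | 2-Ar-2,3-dihydro-4H-pyran-4-one (racemic) | COc1ccc(-c2cc(=O)c3c(OCc4ccccc4)cc(OCc4ccccc4)c(Oc4ccc(C5CC(=O)C=CO5)cc4)c3o2)cc1
F6 | step 5 | 2-Ar-5-iodo-2,3-dihydro-4H-pyran-4-one (racemic) | COc1ccc(-c2cc(=O)c3c(OCc4ccccc4)cc(OCc4ccccc4)c(Oc4ccc(C5CC(=O)C(I)=CO5)cc4)c3o2)cc1
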